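The product at 5.0 min is the charge of substrate minus what the flask has left, so read every run as fractions of that charge and ask how long the catalyst has really worked.

in all of them: reagent 0.936 M; scavenger 0.624 M; impurity 8.1 mM
- north-east: substrate 0.78 M; free catalyst 22 mM; run made earlier
- south-east: substrate 0.78 M; free catalyst 35 mM; run made earlier
- east: substrate 1.2 M; free catalyst 16 mM; run made earlier
- flask: substrate 0.78 M; free catalyst 16 mM; time 5.0 min

- north-east (time / min: substrate / %, product / %): 0.417: 78.2, 20.9; 1.33: 37.7, 60.6; 2.00: 21.3, 77.1; 3.00: 7.7, 93.2; 5.00: 0.6, 99.2; 6.00: 0, 98.1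
- south-east (time / min: substrate / %, product / %): 1.00: 23.9, 77.4; 2.00: 1.3, 97.2; 3.00: 0.1, 98.6; 4.00: 0, 100.3; 5.00: 0, 100.5; 6.00: 0, 100.3
- east (time / min: substrate / %, product / %): 0.500: 86.6, 10.9; 0.833: 80.9, 18.6; 1.50: 67.9, 32.1; 3.00: 43.3, 56.2; 6.00: 22.1, 74.9

(standard deviation of a reading: 1 percentage point)

- part of the substrate that has reacted at 5.0 min
- share of the unused reagent that is free and not bound as idle adduct, at 5.0 min

- the earlier runs were read with a standard deviation of 1 percentage point
- the earlier runs do not show how much of reagent is bound; that part of a forecast is a guess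

1. Take the impurity as a catalyst poison removing free catalyst one for one, which leaves a working fraction of 0.494 of the catalyst charge in this flask against 0.632 in the north-east run.

2. Convert the flask's time into north-east time, the time multiplied by the flask's working catalyst over the north-east run's: 2.84 min.

3. Replace the curve by its mean fall between 2.00 min and 3.00 min, 0.136 min⁻¹ of the charge, which leaves 9.85%.

4. Check that error with the slower mean fall after 3.00 min, 0.0355 min⁻¹, which leaves 8.26%, and commit to the middle, a conversion of 90.9%.

5. Reforge the weak link, the subtraction: the south-east reading at 1.00 min, 23.9% left, falls at 1.94 min of north-east time, beside the north-east 21.3% at 2.00 min, whereas bare charges put it at 1.59 min, where that run stood between 37.7% and 21.3%.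

The forecast, slightly above my reckoning, says 92% and a free share of 60%, adding that "the free share is largely a guess".

The flask gives 91.9% and 86.5%.

    catalyst intermediate C → catalyst intermediate D (k = 23.4 s⁻¹)
    substrate + catalyst intermediate A → catalyst intermediate B (k = 2.81 L mol⁻¹ s⁻¹)
    scavenger + released group → scavenged by-product (k = 3.98 L mol⁻¹ s⁻¹)
    free catalyst + impurity → spent catalyst B (k = 400 L mol⁻¹ s⁻¹)
    reagent + released group ⇌ idle adduct, settled at all times (K = 2.46 L mol⁻¹)
    catalyst intermediate D → free catalyst + product (k = 1.08 s⁻¹)
    catalyst intermediate B → released group + catalyst intermediate C (k = 1.71 s⁻¹)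
    reagent + free catalyst ⇌ catalyst intermediate A (K = 6.60 L mol⁻¹, k = 139 L mol⁻¹ s⁻¹)
    released group + catalyst intermediate C → spent catalyst A (k = 0.00711 L mol⁻¹ s⁻¹)

The free share stands 26 percentage points above the forecast, with 0.0290 M of idle adduct at 5.00 min. Now charge a neighbouring flask with 0.0020 M of impurity and leave the rest as it was: its working catalyst turns 5.0 min into 5.04 min of north-east time, and the north-east run had 0.6% of its substrate left at 5.00 min. That neighbouring flask gives a conversion of 99.2%, with 0.82% of its substrate left.

Readings and results are calculated with constants of no real substance; the scatter is artificial.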